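**Plan**
- Retrosynthesis first cuts the ester between the ring C acyl carbon and ring B O4. It then cuts, in one operation, the ester between the ring B acyl carbon and ring A O4 together with ring B C1–C6, which opens ring B to a linear tetraketide acylketene masked as a diketo-dioxinone.
- Enabling feature: ring B is an orsellinoyl unit. C1 carries the acyl carbon esterified to ring A O4, C2 an OH, C4 an O and C6 a CH3, which is the array an aryl 3,5,7-trioxooctanoate folds into by C2→C7 aldol closure.
- Forward: rings A and C come preformed from methyl orsellinate; the dioxinone side chain is extended by two acetyl units; the ring A phenol is joined and ring B is built in the key step.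
- The benzyl-protected ring C acid chloride is then attached to the unchelated ring B 4-OH, and hydrogenolysis finishes the route.
- Stereochemistry: none has to be set; the two transient sp3 centres of the aldol adduct disappear on aromatisation.

Key step: step 6

Assumption: the target has no stereocentre and no configurationally stable axis, so it is one achiral compound and the request for a single enantiomer is met without stereocontrol.

**Route**

Step 1
Reactants: 1 2,2,6-trimethyl-4H-1,3-dioxin-4-one; 2 acetyl chloride
Product: 3 2,2-dimethyl-6-(2-oxopropyl)-4H-1,3-dioxin-4-one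
Conditions: 1 (2 equiv), LiHMDS (2 equiv), THF, −78 °C; then AcCl (1 equiv), −78 °C; aq. NH4Cl
Reagents that add atoms: none
Why: LiHMDS removes the γ-proton of 1 to give the lithium dienolate, which undergoes vinylogous Claisen-type C-acylation at the exocyclic carbon, the second equivalent of dienolate absorbing the more acidic proton of 3 so that diacylation is suppressed.

Step 2
Reactants: 3 2,2-dimethyl-6-(2-oxopropyl)-4H-1,3-dioxin-4-one; 4 N-methoxy-N-methylacetamide
Product: 5 6-(2,4-dioxopentyl)-2,2-dimethyl-4H-1,3-dioxin-4-one
Conditions: LDA (2.2 equiv), THF, −78 °C; then 4, −78 → −20 °C; 1 M HCl quench; used without storage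
Reagents that add atoms: none
Why: Two equivalents of LDA generate the Weiler-type dianion of 3, whose terminal carbanion attacks the Weinreb amide in a Claisen-type acylation, and the N-methoxy chelate holds the tetrahedral intermediate until the acidic quench so that over-addition is avoided.

Step 3
Reactants: 6 methyl 2,4-dihydroxy-6-methylbenzoate (methyl orsellinate)
Product: 7 methyl 4-(benzyloxy)-2-hydroxy-6-methylbenzoate
Conditions: BnBr (1.05 equiv), K2CO3, acetone, reflux
Reagents that add atoms: benzyl bromide, BrCc1ccccc1
Why: Williamson etherification under weak base should be selective for the 4-OH, because the 2-OH is hydrogen-bonded to the ester carbonyl and is both less acidic and less nucleophilic.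

Step 4
Reactants: 7 methyl 4-(benzyloxy)-2-hydroxy-6-methylbenzoate
Product: 8 methyl 4-(benzyloxy)-2-methoxy-6-methylbenzoate
Conditions: MeI (3 equiv), K2CO3, DMF, 40 °C
Reagents that add atoms: iodomethane, CI
Why: Williamson methylation of the remaining chelated phenol proceeds under more forcing conditions (dipolar solvent, excess iodomethane), and 7 offers no other alkylatable site.

Step 5
Reactants: 8 methyl 4-(benzyloxy)-2-methoxy-6-methylbenzoate
Product: 9 methyl 4-hydroxy-2-methoxy-6-methylbenzoate
Conditions: H2 (1 atm), 10% Pd/C, EtOAc, rt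
Reagents that add atoms: none
Why: Catalytic hydrogenolysis cleaves only the benzylic C–O bond and exposes the ring A 4-OH as the single nucleophilic site for the next step.

Step 6
Reactants: 5 6-(2,4-dioxopentyl)-2,2-dimethyl-4H-1,3-dioxin-4-one; 9 methyl 4-hydroxy-2-methoxy-6-methylbenzoate
Product: 13 methyl 4-[(2,4-dihydroxy-6-methylbenzoyl)oxy]-2-methoxy-6-methylbenzoate, via acylketene 10 (not isolated), via triketo aryl ester 11 (not isolated), via aldol adduct 12 (not isolated)
Conditions: 9 (1 equiv), 5 (1.5 equiv, in portions), PhMe (concentrated), 110 °C; cool, Et3N, CH2Cl2, 0 °C → rt; evaporate; HCl (4 M in 1,4-dioxane), rt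
Reagents that add atoms: none
Why: Heating 5 triggers a retro-hetero-Diels–Alder loss of acetone to acylketene 10, whose sp ketene carbon is captured by the ring A phenol oxygen of 9 to give triketo aryl ester 11, so the crowded B acyl–O(A) bond is made before any ortho substituent exists. Triethylamine then enolises C2 of 11, which adds to the C7 ketone in a 6-(enolendo)-exo-trig aldol closure that forges the future ring B C1–C6 bond (adduct 12), and anhydrous HCl dehydrates 12, after which enolisation aromatises ring B. The closest known reaction type is the thermolysis of diketo-dioxinones with alcohol or phenol trapping, followed by biomimetic aldol aromatisation of the triketo ester to a resorcylate. No stereocentre has to be controlled, since the two sp3 centres of 12 are lost on aromatisation. The step needs intermolecular capture of 10 to outrun its own collapse to a pyrone, which the high concentration of 9 from the outset should secure, and it needs C2→C7 aldol closure in place of O5→C1 lactonisation or C6→C1 Claisen closure that would expel the aryloxide, which a metal-free, non-nucleophilic amine base in aprotic solvent followed by acid in a non-nucleophilic medium should secure. The two ring B hydroxyls emerge differentiated, the 2-OH being hydrogen-bonded to the new ester carbonyl, which step 11 relies on.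

Step 7
Reactants: 6 methyl 2,4-dihydroxy-6-methylbenzoate
Product: 14 methyl 2-hydroxy-4-methoxy-6-methylbenzoate
Conditions: MeI (1.1 equiv), K2CO3 (1.1 equiv), acetone, rt
Reagents that add atoms: iodomethane, CI
Why: The same chelation-based difference between the two hydroxyls of 6 lets one equivalent of iodomethane under weak base methylate only the 4-OH (Williamson etherification).

Step 8
Reactants: 14 methyl 2-hydroxy-4-methoxy-6-methylbenzoate
Product: 15 methyl 2-(benzyloxy)-4-methoxy-6-methylbenzoate
Conditions: BnBr (1.5 equiv), K2CO3, DMF, 60 °C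
Reagents that add atoms: benzyl bromide, BrCc1ccccc1
Why: Williamson benzylation of the chelated 2-OH under forcing conditions installs a group that keeps this phenol out of the later acylation and can be removed by hydrogenolysis without touching aryl esters.

Step 9
Reactants: 15 methyl 2-(benzyloxy)-4-methoxy-6-methylbenzoate
Product: 16 2-(benzyloxy)-4-methoxy-6-methylbenzoic acid
Conditions: KOH, DMSO/H2O, 90 °C; then aq. HCl
Reagents that add atoms: potassium hydroxide, [K+].[OH-]
Why: Saponification of the di-ortho-substituted methyl ester needs hot hydroxide in a dipolar aprotic medium, conditions under which the benzyl and methyl aryl ethers are inert.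

Step 10
Reactants: 16 2-(benzyloxy)-4-methoxy-6-methylbenzoic acid
Product: 17 2-(benzyloxy)-4-methoxy-6-methylbenzoyl chloride
Conditions: (COCl)2, DMF (cat.), CH2Cl2, 0 °C → rt; evaporate, use crude
Reagents that add atoms: oxalyl chloride, O=C(Cl)C(=O)Cl
Why: Vilsmeier-type activation by oxalyl chloride and catalytic DMF converts the acid to the acyl chloride under cold, non-forcing conditions that spare the benzyl ether, and all by-products are volatile.

Step 11
Reactants: 13 methyl 4-[(2,4-dihydroxy-6-methylbenzoyl)oxy]-2-methoxy-6-methylbenzoate; 17 2-(benzyloxy)-4-methoxy-6-methylbenzoyl chloride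
Product: 18 methyl 4-({4-[(2-(benzyloxy)-4-methoxy-6-methylbenzoyl)oxy]-2-hydroxy-6-methylbenzoyl}oxy)-2-methoxy-6-methylbenzoate
Conditions: Et3N (1.2 equiv), DMAP (cat.), CH2Cl2, 0 °C → rt
Reagents that add atoms: none
Why: DMAP-catalysed acyl transfer from the acid chloride should occur at the ring B 4-OH, the more acidic and unhindered hydroxyl, while the 2-OH stays hydrogen-bonded to the neighbouring aryl ester carbonyl.

Step 12
Reactants: 18 methyl 4-({4-[(2-(benzyloxy)-4-methoxy-6-methylbenzoyl)oxy]-2-hydroxy-6-methylbenzoyl}oxy)-2-methoxy-6-methylbenzoate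
Product: 19 methyl 4-({2-hydroxy-4-[(2-hydroxy-4-methoxy-6-methylbenzoyl)oxy]-6-methylbenzoyl}oxy)-2-methoxy-6-methylbenzoate
Conditions: H2 (1 atm), 10% Pd/C, EtOAc, rt
Reagents that add atoms: none
Why: Hydrogenolysis over palladium removes the benzyl ether under neutral conditions that leave both aryl ester links and the methyl ester intact, giving the target.

**Compound list**
1 | 2,2,6-trimethyl-4H-1,3-dioxin-4-one | CC1=CC(=O)OC(C)(C)O1 | starting material
2 | acetyl chloride | CC(=O)Cl | starting material
3 | 2,2-dimethyl-6-(2-oxopropyl)-4H-1,3-dioxin-4-one | CC(=O)CC1=CC(=O)OC(C)(C)O1 | intermediate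
4 | N-methoxy-N-methylacetamide | CC(=O)N(C)OC | starting material
5 | 6-(2,4-dioxopentyl)-2,2-dimethyl-4H-1,3-dioxin-4-one | CC(=O)CC(=O)CC1=CC(=O)OC(C)(C)O1 | intermediate
6 | methyl 2,4-dihydroxy-6-methylbenzoate | COC(=O)c1c(C)cc(O)cc1O | starting material
7 | methyl 4-(benzyloxy)-2-hydroxy-6-methylbenzoate | COC(=O)c1c(C)cc(OCc2ccccc2)cc1O | intermediate
8 | methyl 4-(benzyloxy)-2-methoxy-6-methylbenzoate | COC(=O)c1c(C)cc(OCc2ccccc2)cc1OC | intermediate
9 | methyl 4-hydroxy-2-methoxy-6-methylbenzoate | COC(=O)c1c(C)cc(O)cc1OC | intermediate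
10 | 3,5,7-trioxooct-1-en-1-one (acylketene, not isolated) | CC(=O)CC(=O)CC(=O)C=C=O | intermediate
11 | methyl 2-methoxy-6-methyl-4-[(3,5,7-trioxooctanoyl)oxy]benzoate (triketo aryl ester, not isolated) | COC(=O)c1c(C)cc(OC(=O)CC(=O)CC(=O)CC(C)=O)cc1OC | intermediate
12 | methyl 4-{[(2-hydroxy-2-methyl-4,6-dioxocyclohexyl)carbonyl]oxy}-2-methoxy-6-methylbenzoate (aldol adduct, not isolated, transient mixture of stereoisomers) | COC(=O)c1c(C)cc(OC(=O)C2C(=O)CC(=O)CC2(C)O)cc1OC | intermediate
13 | methyl 4-[(2,4-dihydroxy-6-methylbenzoyl)oxy]-2-methoxy-6-methylbenzoate | COC(=O)c1c(C)cc(OC(=O)c2c(C)cc(O)cc2O)cc1OC | intermediate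
14 | methyl 2-hydroxy-4-methoxy-6-methylbenzoate | COC(=O)c1c(C)cc(OC)cc1O | intermediate
15 | methyl 2-(benzyloxy)-4-methoxy-6-methylbenzoate | COC(=O)c1c(C)cc(OC)cc1OCc1ccccc1 | intermediate
16 | 2-(benzyloxy)-4-methoxy-6-methylbenzoic acid | OC(=O)c1c(C)cc(OC)cc1OCc1ccccc1 | intermediate
17 | 2-(benzyloxy)-4-methoxy-6-methylbenzoyl chloride | ClC(=O)c1c(C)cc(OC)cc1OCc1ccccc1 | intermediate
18 | methyl 4-({4-[(2-(benzyloxy)-4-methoxy-6-methylbenzoyl)oxy]-2-hydroxy-6-methylbenzoyl}oxy)-2-methoxy-6-methylbenzoate | COC(=O)c1c(C)cc(OC(=O)c2c(C)cc(OC(=O)c3c(C)cc(OC)cc3OCc3ccccc3)cc2O)cc1OC | intermediate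
19 | methyl 4-({2-hydroxy-4-[(2-hydroxy-4-methoxy-6-methylbenzoyl)oxy]-6-methylbenzoyl}oxy)-2-methoxy-6-methylbenzoate | COC(=O)c1c(C)cc(OC(=O)c2c(C)cc(OC(=O)c3c(C)cc(OC)cc3O)cc2O)cc1OC | target

**Step count**
Total: 12 steps. Longest linear sequence: 6 steps (6 → 7 → 8 → 9 → 13 → 18 → 19; the ring C branch 6 → 14 → 15 → 16 → 17 → 18 → 19 is equally long).

**Steps most likely to fail**

Step 6. The acylketene may cyclise on its own enol oxygen faster than the electron-poor phenol captures it. After capture, the triketo aryl ester may close by lactonisation or Claisen C-acylation with loss of the good aryloxide leaving group instead of by the aldol path. The fallback builds the same ester by classical depside condensation; it sets out from 6 and phenol 9 and comes back at 13. Exhaustive benzylation of 6 (BnBr, K2CO3, DMF, 60 °C) should give methyl 2,4-bis(benzyloxy)-6-methylbenzoate F1. Saponification (KOH, aq. DMSO, 90 °C) should give 2,4-bis(benzyloxy)-6-methylbenzoic acid F2. Condensation of F2 with 9 through the mixed trifluoroacetic anhydride (TFAA, toluene, rt) should give methyl 4-{[2,4-bis(benzyloxy)-6-methylbenzoyl]oxy}-2-methoxy-6-methylbenzoate F3. Hydrogenolysis of both benzyl ethers (H2, Pd/C, EtOAc) returns to 13.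

Step 2. Acyl transfer from the amide to the dianion may stall, or proton exchange between dianion and product may cap the conversion, and the enol-rich diketone may self-condense during work-up. The fallback reaches the same oxidation level by aldol addition and oxidation; it sets out from 3 and comes back at 5. The dianion of 3 (LDA, THF, −78 °C) is trapped with acetaldehyde to give racemic 6-(4-hydroxy-2-oxopentyl)-2,2-dimethyl-4H-1,3-dioxin-4-one F4. Dess–Martin oxidation (CH2Cl2, rt) then removes the stereocentre and returns to 5.

Step 11. Acyl transfer from the doubly ortho-substituted acid chloride may be sluggish, which would let acylation at the chelated 2-OH or base-mediated acyl scrambling among the aryl esters compete. The fallback repeats the ketene logic of step 6 so that the hindered ester is again made from an unhindered ketene; it sets out from 13 and 5 and comes back at 19 without passing through 18. Thermolysis of 5 with 13 (PhMe, 110 °C) should give, through acylketene 10, methyl 4-({2-hydroxy-6-methyl-4-[(3,5,7-trioxooctanoyl)oxy]benzoyl}oxy)-2-methoxy-6-methylbenzoate F5. Et3N then HCl/dioxane should take it through methyl 4-[(2-hydroxy-4-{[(2-hydroxy-2-methyl-4,6-dioxocyclohexyl)carbonyl]oxy}-6-methylbenzoyl)oxy]-2-methoxy-6-methylbenzoate F6 to methyl 4-({4-[(2,4-dihydroxy-6-methylbenzoyl)oxy]-2-hydroxy-6-methylbenzoyl}oxy)-2-methoxy-6-methylbenzoate F7. Methylation of the only unchelated hydroxyl of F7 (MeI, 1 equiv, K2CO3, acetone, rt) gives 19.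

**Further compounds**
F1 | step 6 | methyl 2,4-bis(benzyloxy)-6-methylbenzoate | COC(=O)c1c(C)cc(OCc2ccccc2)cc1OCc1ccccc1
F2 | step 6 | 2,4-bis(benzyloxy)-6-methylbenzoic acid | OC(=O)c1c(C)cc(OCc2ccccc2)cc1OCc1ccccc1
F3 | step 6 | methyl 4-{[2,4-bis(benzyloxy)-6-methylbenzoyl]oxy}-2-methoxy-6-methylbenzoate | COC(=O)c1c(C)cc(OC(=O)c2c(C)cc(OCc3ccccc3)cc2OCc2ccccc2)cc1OC
F4 | step 2 | 6-(4-hydroxy-2-oxopentyl)-2,2-dimethyl-4H-1,3-dioxin-4-one (racemic) | CC(O)CC(=O)CC1=CC(=O)OC(C)(C)O1
F5 | step 11 | methyl 4-({2-hydroxy-6-methyl-4-[(3,5,7-trioxooctanoyl)oxy]benzoyl}oxy)-2-methoxy-6-methylbenzoate | COC(=O)c1c(C)cc(OC(=O)c2c(C)cc(OC(=O)CC(=O)CC(=O)CC(C)=O)cc2O)cc1OC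
F6 | step 11 | methyl 4-[(2-hydroxy-4-{[(2-hydroxy-2-methyl-4,6-dioxocyclohexyl)carbonyl]oxy}-6-methylbenzoyl)oxy]-2-methoxy-6-methylbenzoate (mixture of stereoisomers) | COC(=O)c1c(C)cc(OC(=O)c2c(C)cc(OC(=O)C3C(=O)CC(=O)CC3(C)O)cc2O)cc1OC
F7 | step 11 | methyl 4-({4-[(2,4-dihydroxy-6-methylbenzoyl)oxy]-2-hydroxy-6-methylbenzoyl}oxy)-2-methoxy-6-methylbenzoate | COC(=O)c1c(C)cc(OC(=O)c2c(C)cc(OC(=O)c3c(C)cc(O)cc3O)cc2O)cc1OC
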